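**Retrosynthetic overview**
1. Endgame: the C8 p-hydroxybenzoate (acylation), C8–OH/C7–H (hydroboration of a C7=C8 alkene) and the C4 carbinol (methyl addition to a C4 ketone) lead back to a 6β-benzyloxy bicyclo[5.3.0]deca-1(10),7-dien-4-one.
2. Key disconnection: the seven-membered ring (C1, C5, C6, C7, C8, C9, C10) is opened by a retro-[3,3] step across C5–C6 with re-formation of a C8–C10 bond. This gives a cis-1,2-dialkenylcyclopropane (C8–C9–C10, a temporary ring) carrying a cyclopent-2-enone (C4=O, C5=C1) on C10 and an enol ether (C7=C6–OBn) on C8.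
3. Enabling feature: the seven-membered ring holds the C1=C10 alkene and, across the C9 methylene, the C7–C8 pair that can emerge as a second alkene, while C4–O and C6–O stand 1,3 across C5 (aldol pattern). C5–C6 is therefore the σ-bond made in a divinylcyclopropane–cycloheptadiene rearrangement; the enol ether is released in the flask from a dibenzyl acetal.
4. Ring order: cyclopropane (asymmetric intramolecular cyclopropanation, held cis as a fused lactone) → cyclopentenone (Stetter/aldol) → seven-membered ring last, with the cyclopropane consumed.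

Key step: step 11

Numbering: guaiane numbering is used for the bicyclic compounds and for the corresponding atoms of their precursors (C1/C5 ring fusion, C4 carbinol carbon, C10 methyl-bearing alkene carbon); α is the face of H-5.
Assumption: the sense of induction in step 3 is taken by analogy with allyl diazoacetate cyclisations by dirhodium carboxamidates, i.e. the (4R)-catalyst is assumed to give the (1S,5R)-lactone; if the opposite sense is found, the (4S)-catalyst is used and nothing else changes.

**Route**

Step 1
Reactants: 1 2-methylprop-2-en-1-ol; 2 bromoacetyl bromide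
Product: 3 2-methylallyl bromoacetate
Conditions: NaHCO3, MeCN, 0 °C
Reagents that add atoms: bromoacetyl bromide (2), O=C(Br)CBr
Why: O-acylation of the primary allylic alcohol by the acyl bromide (esterification) is much faster than displacement of the alkyl bromide, and no stereocentre is formed.

Step 2
Reactants: 3 2-methylallyl bromoacetate; 4 N,N'-bis(p-toluenesulfonyl)hydrazine
Product: 5 2-methylallyl diazoacetate
Conditions: DBU, THF, 0 °C
Reagents that add atoms: N,N'-bis(p-toluenesulfonyl)hydrazine (4), Cc1ccc(cc1)S(=O)(=O)NNS(=O)(=O)c1ccc(C)cc1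
Why: N-alkylation of the ditosylhydrazine by the bromoacetate followed by two base-induced sulfinate eliminations (Bamford–Stevens-type) gives the diazoacetate under mild conditions.

Step 3
Reactants: 5 2-methylallyl diazoacetate
Product: 6 (1S,5R)-5-methyl-3-oxabicyclo[3.1.0]hexan-2-one
Conditions: Rh2(4R-MPPIM)4 (1 mol%), CH2Cl2, reflux, slow addition of 5
Reagents that add atoms: none
Why: Intramolecular rhodium-carbenoid cyclopropanation of the 1,1-disubstituted alkene, in which the ester tether enforces the cis-fused lactone (C7 carbonyl and C1H2–O on the same face) and the chiral carboxamidate catalyst sets the absolute configuration of C8 and C10.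

Step 4
Reactants: 6 lactone; 7 isopropyllithium
Product: 8 1-[(1S,2R)-2-(hydroxymethyl)-2-methylcyclopropyl]-2-methylpropan-1-one
Conditions: i-PrLi (1.1 equiv), Et2O, −78 °C; aq. NH4Cl
Reagents that add atoms: isopropyllithium (7), CC(C)[Li]
Why: Single 1,2-addition of a hindered secondary alkyllithium to the lactone gives a tetrahedral lithium hemiketalate that is stable at −78 °C and collapses to the hydroxy ketone (in equilibrium with its hemiketal) on work-up, while the cyclopropane CH is not enolised so the cis arrangement is kept.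

Step 5
Reactants: 8 hydroxy ketone; 9 tert-butyl(chloro)diphenylsilane
Product: 10 TBDPS ether of 8
Conditions: imidazole, DMF, rt
Reagents that add atoms: tert-butyl(chloro)diphenylsilane (9), CC(C)(C)[Si](Cl)(c1ccccc1)c1ccccc1
Why: Silylation of the primary hydroxyl of the open-chain form drains the hemiketal equilibrium and gives a free ketone for the olefination.

Step 6
Reactants: 10 TBDPS keto ether; 11 (benzyloxymethyl)triphenylphosphonium chloride; 12 benzyl alcohol
Product: 14 dibenzyl acetal of the one-carbon homologated aldehyde (TBDPS ether; both C7 epimers), via benzyl enol ether 13 (not isolated)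
Conditions: 11, KOt-Bu, THF, 0 °C → rt; then BnOH, PPTS (cat.), CH2Cl2, rt
Reagents that add atoms: (benzyloxymethyl)triphenylphosphonium chloride (11), [Cl-].C(OCc1ccccc1)[P+](c1ccccc1)(c1ccccc1)c1ccccc1; benzyl alcohol (12), OCc1ccccc1
Why: Wittig alkoxymethylenation adds C6 as an enol ether (E/Z mixture), and acid-catalysed addition of benzyl alcohol stores this vinyl group as a base-stable acetal, the new C7 centre forming as both epimers, which is harmless because C7 becomes sp2 again in step 11.

Step 7
Reactants: 14 silyl ether acetal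
Product: 15 primary alcohol (desilylated 14)
Conditions: TBAF, THF, rt
Reagents that add atoms: none
Why: Fluoride-induced desilylation leaves the acetal untouched, and the product is handled on base-washed silica to prevent acid-catalysed transacetalisation by the free hydroxyl.

Step 8
Reactants: 15 alcohol
Product: 16 (1R,2R)-2-[1,1-bis(benzyloxy)-3-methylbutan-2-yl]-1-methylcyclopropane-1-carbaldehyde
Conditions: TPAP (cat.), NMO, 4 Å MS, CH2Cl2, rt
Reagents that add atoms: none
Why: Neutral perruthenate oxidation of the primary alcohol stops at the aldehyde, which has no α-hydrogen and therefore cannot epimerise or self-condense.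

Step 9
Reactants: 16 aldehyde; 17 but-3-en-2-one
Product: 18 1-{(1R,2R)-2-[1,1-bis(benzyloxy)-3-methylbutan-2-yl]-1-methylcyclopropyl}pentane-1,4-dione
Conditions: 3-benzyl-5-(2-hydroxyethyl)-4-methylthiazolium chloride (cat.), Et3N (cat.), dioxane, 75 °C
Reagents that add atoms: but-3-en-2-one (17), CC(=O)C=C
Why: Stetter reaction, in which the thiazolylidene converts the aldehyde into an acyl-anion equivalent that adds 1,4 to methyl vinyl ketone to give the 1,4-diketone directly.

Step 10
Reactants: 18 1,4-diketone
Product: 19 3-{(1R,2R)-2-[1,1-bis(benzyloxy)-3-methylbutan-2-yl]-1-methylcyclopropyl}cyclopent-2-en-1-one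
Conditions: KOH, EtOH, 50 °C
Reagents that add atoms: none
Why: Intramolecular aldol condensation in which the only pairing that closes a five-membered ring is the C5 methyl enolate on the C1 ketone (C10 is quaternary), giving the 3-substituted cyclopentenone while the acetal is inert to base and no oxy-vinyl group is yet present to rearrange prematurely.

Step 11
Reactants: 19 cyclopentenone dibenzyl acetal
Product: 21 6β-(benzyloxy)-15-nor-5αH-guaia-1(10),7-dien-4-one, via E-enol ether 20 (not isolated)
Conditions: PPTS (10 mol%), toluene, 90 °C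
Reagents that add atoms: none
Why: The pyridinium acid reversibly ionises the dibenzyl acetal to the benzyloxocarbenium ion, which loses H-7 to give the E and Z benzyl enol ethers that stay in equilibrium with each other through the ion and the acetal. The E isomer 20 is a cis-1,2-dialkenylcyclopropane and undergoes the divinylcyclopropane–cycloheptadiene (Cope) rearrangement, the closest known reaction type being the thermal rearrangement of β-(cis-2-vinylcyclopropyl) enones to hydroazulenones. The seven-membered ring closes by a concerted [3,3] sigmatropic shift through the boat transition state with both alkenyl groups over the three-membered ring: the C8–C10 cyclopropane bond breaks, C5–C6 forms, and C1=C10 and C7=C8 appear (a 3→7 ring expansion driven by loss of cyclopropane strain). C5 and C6 are set by the geometry of that transition state: the cyclopropane centres C8 and C10 from step 3 decide which face of C5 and of C6 bonds, the cyclopentenone ring forces H-5 to the inside position, and the E geometry puts H-6 inside and OBn outside, so H-5 and H-6 end cis (5α-H, 6β-OBn). The step needs geometric selectivity (only the E enol ether, with hydrogen pointing at the C9 methylene, should reach the boat, while the Z isomer would carry OBn inside, should be far slower and is fed back through the oxocarbenium ion, so both isomers converge on 21) and chemoselectivity of the acid (a pyridinium salt ionises an acetal much faster than it enolises the β,γ-unsaturated ketone, so C5 and the 1(10) alkene of the product should hold).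

Step 12
Reactants: 21 bicyclic dienone; 22 methyllithium
Product: 23 6β-(benzyloxy)-5αH-guaia-1(10),7-dien-4β-ol
Conditions: MeLi, anhydrous CeCl3, THF, −78 °C; aq. NH4Cl
Reagents that add atoms: methyllithium (22), C[Li]
Why: Organocerium 1,2-addition is non-basic enough to avoid enolisation of the doubly activated C5–H and β-elimination of the benzyloxy group, and the methyl group should enter the cyclopentanone face anti to the C6 branch (syn to H-5), setting C4 with CH3 α and OH β.

Step 13
Reactants: 23 dienol; 24 borane–tetrahydrofuran; 25 hydrogen peroxide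
Product: 27 6β-(benzyloxy)-5αH,7αH-guai-1(10)-ene-4β,8α-diol, via C8 alkylborane 26 (not isolated)
Conditions: BH3·THF, THF, 0 °C → rt; then NaOH, H2O2, 0 °C
Reagents that add atoms: borane–tetrahydrofuran (24), [BH3-][O+]1CCCC1 (boron stays only in 26); hydrogen peroxide (25), OO
Why: Hydroboration–oxidation places boron on the less substituted C8 of the trisubstituted alkene (the tetrasubstituted C1=C10 reacts far more slowly), and syn addition from the α-face, anti to the allylic 6β-benzyloxy group and the 4β-oxygen, should set C7 (H α, isopropyl β) and C8 (OH α) together.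

Step 14
Reactants: 27 diol; 28 4-(benzyloxy)benzoyl chloride
Product: 29 6β-(benzyloxy)-4β-hydroxy-5αH,7αH-guai-1(10)-en-8α-yl 4-(benzyloxy)benzoate
Conditions: Et3N, DMAP, CH2Cl2, rt
Reagents that add atoms: 4-(benzyloxy)benzoyl chloride (28), ClC(=O)c1ccc(OCc2ccccc2)cc1
Why: DMAP-catalysed acylation takes place at the only secondary hydroxyl (C8) with retention, the tertiary C4 hydroxyl being unreactive under these conditions.

Step 15
Reactants: 29 dibenzyl-protected ester
Product: 30 4β,6β-dihydroxy-5αH,7αH-guai-1(10)-en-8α-yl 4-hydroxybenzoate (target)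
Conditions: H2 (1 atm), Pd(OH)2/C, EtOAc, rt
Reagents that add atoms: none
Why: Hydrogenolysis cleaves the aryl and the alkyl benzyl ether in one operation, and the tetrasubstituted alkene and the non-allylic, non-benzylic C–O bonds of the core should not be reduced at atmospheric pressure.

**Compound list**
1 | 2-methylprop-2-en-1-ol (methallyl alcohol) | CC(=C)CO | starting material
2 | bromoacetyl bromide | O=C(Br)CBr | starting material
3 | 2-methylallyl bromoacetate | CC(=C)COC(=O)CBr | intermediate
4 | N,N'-bis(p-toluenesulfonyl)hydrazine | Cc1ccc(cc1)S(=O)(=O)NNS(=O)(=O)c1ccc(C)cc1 | starting material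
5 | 2-methylallyl diazoacetate | CC(=C)COC(=O)C=[N+]=[N-] | intermediate
6 | (1S,5R)-5-methyl-3-oxabicyclo[3.1.0]hexan-2-one | C[C@@]12C[C@@H]1C(=O)OC2 | intermediate
7 | isopropyllithium | CC(C)[Li] | starting material
8 | 1-[(1S,2R)-2-(hydroxymethyl)-2-methylcyclopropyl]-2-methylpropan-1-one (acyl and CH2OH cis) | C[C@@]1(CO)C[C@@H]1C(=O)C(C)C | intermediate
9 | tert-butyl(chloro)diphenylsilane | CC(C)(C)[Si](Cl)(c1ccccc1)c1ccccc1 | starting material
10 | 1-[(1S,2R)-2-({[tert-butyl(diphenyl)silyl]oxy}methyl)-2-methylcyclopropyl]-2-methylpropan-1-one | C[C@@]1(CO[Si](c2ccccc2)(c2ccccc2)C(C)(C)C)C[C@@H]1C(=O)C(C)C | intermediate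
11 | (benzyloxymethyl)triphenylphosphonium chloride | [Cl-].C(OCc1ccccc1)[P+](c1ccccc1)(c1ccccc1)c1ccccc1 | starting material
12 | benzyl alcohol | OCc1ccccc1 | starting material
13 | benzyl enol ether (E/Z mixture): cis-cyclopropane as in 10 with a 1-(benzyloxy)-3-methylbut-1-en-2-yl group on the CH carbon | C[C@@]1(CO[Si](c2ccccc2)(c2ccccc2)C(C)(C)C)C[C@@H]1C(=COCc1ccccc1)C(C)C | intermediate
14 | dibenzyl acetal: (1R,2R)-cyclopropane with CH3 and CH2OTBDPS on C1 and a cis 1,1-bis(benzyloxy)-3-methylbutan-2-yl group on C2 (both epimers at the side-chain CH) | C[C@@]1(CO[Si](c2ccccc2)(c2ccccc2)C(C)(C)C)C[C@@H]1C(C(C)C)C(OCc1ccccc1)OCc1ccccc1 | intermediate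
15 | {(1R,2R)-2-[1,1-bis(benzyloxy)-3-methylbutan-2-yl]-1-methylcyclopropyl}methanol | C[C@@]1(CO)C[C@@H]1C(C(C)C)C(OCc1ccccc1)OCc1ccccc1 | intermediate
16 | (1R,2R)-2-[1,1-bis(benzyloxy)-3-methylbutan-2-yl]-1-methylcyclopropane-1-carbaldehyde | C[C@@]1(C=O)C[C@@H]1C(C(C)C)C(OCc1ccccc1)OCc1ccccc1 | intermediate
17 | but-3-en-2-one (methyl vinyl ketone) | CC(=O)C=C | starting material
18 | 1-{(1R,2R)-2-[1,1-bis(benzyloxy)-3-methylbutan-2-yl]-1-methylcyclopropyl}pentane-1,4-dione | C[C@@]1(C(=O)CCC(C)=O)C[C@@H]1C(C(C)C)C(OCc1ccccc1)OCc1ccccc1 | intermediate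
19 | 3-{(1R,2R)-2-[1,1-bis(benzyloxy)-3-methylbutan-2-yl]-1-methylcyclopropyl}cyclopent-2-en-1-one | C[C@@]1(C2=CC(=O)CC2)C[C@@H]1C(C(C)C)C(OCc1ccccc1)OCc1ccccc1 | intermediate
20 | 3-{(1R,2S)-2-[(E)-1-(benzyloxy)-3-methylbut-1-en-2-yl]-1-methylcyclopropyl}cyclopent-2-en-1-one (alkenyl groups cis) | C[C@@]1(C2=CC(=O)CC2)C[C@@H]1/C(C(C)C)=C/OCc1ccccc1 | intermediate
21 | 6β-(benzyloxy)-15-nor-5αH-guaia-1(10),7-dien-4-one (6-benzyloxy-7-isopropyl-10-methylbicyclo[5.3.0]deca-1(10),7-dien-4-one, H-5 α, OBn β) | CC1=C2CCC(=O)[C@@H]2[C@H](OCc3ccccc3)C(C(C)C)=CC1 | intermediate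
22 | methyllithium | C[Li] | starting material
23 | 6β-(benzyloxy)-5αH-guaia-1(10),7-dien-4β-ol (4α-CH3) | CC1=C2CC[C@](C)(O)[C@@H]2[C@H](OCc3ccccc3)C(C(C)C)=CC1 | intermediate
24 | borane–tetrahydrofuran | [BH3-][O+]1CCCC1 | starting material
25 | hydrogen peroxide | OO | starting material
26 | C8 alkylborane of 23 (drawn as the monoalkylborane; boron 8α, H-7 α) | CC1=C2CC[C@](C)(O)[C@@H]2[C@H](OCc3ccccc3)[C@H](C(C)C)[C@@H](B)C1 | intermediate
27 | 6β-(benzyloxy)-5αH,7αH-guai-1(10)-ene-4β,8α-diol | CC1=C2CC[C@](C)(O)[C@@H]2[C@H](OCc3ccccc3)[C@H](C(C)C)[C@@H](O)C1 | intermediate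
28 | 4-(benzyloxy)benzoyl chloride | ClC(=O)c1ccc(OCc2ccccc2)cc1 | starting material
29 | 6β-(benzyloxy)-4β-hydroxy-5αH,7αH-guai-1(10)-en-8α-yl 4-(benzyloxy)benzoate | CC1=C2CC[C@](C)(O)[C@@H]2[C@H](OCc3ccccc3)[C@H](C(C)C)[C@@H](OC(=O)c3ccc(OCc4ccccc4)cc3)C1 | intermediate
30 | (4S,5S,6R,7S,8S)-4,6-dihydroxyguai-1(10)-en-8-yl 4-hydroxybenzoate (4β,6β-diol, 5α-H, 7β-isopropyl, 8α-ester) | CC1=C2CC[C@](C)(O)[C@@H]2[C@H](O)[C@H](C(C)C)[C@@H](OC(=O)c2ccc(O)cc2)C1 | target

**Step count:** 15 steps in total; longest linear sequence 15 steps (from 1).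

**Steps most likely to fail**

1. Step 11 (key step). What may go wrong: the acetal ionises too slowly, so that harsher acid is needed. Under it the product ketone enolises, with loss of the C5 configuration, drift of the 1(10) alkene into conjugation and β-elimination of benzyl alcohol. Fallback, from 19 back to 21, with the oxy-vinyl group made without acid: 19 is hydrolysed (AcOH, THF, H2O, rt) to the keto aldehyde F1. O-Silylation of the aldehyde (TBSOTf 1.0 equiv, Et3N, CH2Cl2, −78 °C) gives the silyl enol ethers F2 as an E/Z mixture. On warming to room temperature the E isomer should rearrange by the same [3,3] shift to the 6β-silyloxy dienone F3, while the Z isomer is recovered, hydrolysed to F1 and recycled. HF·pyridine (THF, 0 °C) frees the β-hydroxy ketone F4, and benzyl trichloroacetimidate with catalytic TfOH (CH2Cl2/cyclohexane, 0 °C) benzylates it to 21.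

2. Step 9. What may go wrong: the acyl-anion equivalent forms slowly from the α-quaternary aldehyde, so that catalyst-adduct side reactions and polymerisation of the enone consume the reagents. Fallback, from 16 back to 18, with organometallic addition, oxidation and Wacker oxidation in place of umpolung: but-3-enylmagnesium bromide (THF, −78 °C) adds to 16 to give the secondary alcohol F5. TPAP/NMO oxidises it to the butenyl ketone F6. Wacker oxidation of the terminal alkene (PdCl2 cat., Cu(OAc)2, O2, DMF/H2O) converts it into the methyl ketone, which is 18.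

3. Step 6. What may go wrong: the bulky alkoxymethylene ylide attacks the hindered cyclopropyl isopropyl ketone slowly, so that enolisation and base-induced cis-to-trans epimerisation at the cyclopropane CH take over. Fallback, from 10 back to 14, with a small carbon nucleophile and a reduction: reductive cyanation with TosMIC (KOt-Bu, DME/EtOH, 0 °C → rt) turns the ketone into the nitrile F7. DIBAL-H (toluene, −78 °C, then aqueous work-up) gives the aldehyde F8. Benzyl alcohol (3 equiv), PPTS and MgSO4 in CH2Cl2 acetalise it to 14.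

Further compounds
F1 | step 11 | 2-[(1R,2R)-2-methyl-2-(3-oxocyclopent-1-en-1-yl)cyclopropyl]-3-methylbutanal (both epimers at the side-chain CH) | C[C@@]1(C2=CC(=O)CC2)C[C@@H]1C(C(C)C)C=O
F2 | step 11 | tert-butyldimethylsilyl enol ethers of F1 (E/Z mixture) | C[C@@]1(C2=CC(=O)CC2)C[C@@H]1C(C(C)C)=CO[Si](C)(C)C(C)(C)C
F3 | step 11 | 6β-(tert-butyldimethylsilyloxy)-15-nor-5αH-guaia-1(10),7-dien-4-one | CC1=C2CCC(=O)[C@@H]2[C@H](O[Si](C)(C)C(C)(C)C)C(C(C)C)=CC1
F4 | step 11 | 6β-hydroxy-15-nor-5αH-guaia-1(10),7-dien-4-one | CC1=C2CCC(=O)[C@@H]2[C@H](O)C(C(C)C)=CC1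
F5 | step 9 | 1-{(1R,2R)-2-[1,1-bis(benzyloxy)-3-methylbutan-2-yl]-1-methylcyclopropyl}pent-4-en-1-ol (carbinol epimers) | C[C@@]1(C(O)CCC=C)C[C@@H]1C(C(C)C)C(OCc1ccccc1)OCc1ccccc1
F6 | step 9 | 1-{(1R,2R)-2-[1,1-bis(benzyloxy)-3-methylbutan-2-yl]-1-methylcyclopropyl}pent-4-en-1-one | C[C@@]1(C(=O)CCC=C)C[C@@H]1C(C(C)C)C(OCc1ccccc1)OCc1ccccc1
F7 | step 6 | 2-[(1R,2R)-2-({[tert-butyl(diphenyl)silyl]oxy}methyl)-2-methylcyclopropyl]-3-methylbutanenitrile (both epimers at the side-chain CH) | C[C@@]1(CO[Si](c2ccccc2)(c2ccccc2)C(C)(C)C)C[C@@H]1C(C#N)C(C)C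
F8 | step 6 | 2-[(1R,2R)-2-({[tert-butyl(diphenyl)silyl]oxy}methyl)-2-methylcyclopropyl]-3-methylbutanal (both epimers at the side-chain CH) | C[C@@]1(CO[Si](c2ccccc2)(c2ccccc2)C(C)(C)C)C[C@@H]1C(C=O)C(C)C
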